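**Retrosynthetic overview**

1. The target comes from global desilylation of a tetrahydrofuran that is closed last, by acid-mediated O1–C2 etherification of a triol at its 4-methoxybenzylic carbinol. The triol comes from LiBH4 reduction of a trans α-(aryl-hydroxymethyl)-β-(arylmethyl)-γ-butyrolactone, itself the hydrolysis product of a silyl ortho-ester oxetane.
2. The oxetane comes from a Paternò–Büchi [2+2] of O-silyl isovanillin with the ketene silyl acetal of the (S)-β-(arylmethyl)butyrolactone, an enol ether reached in one step from the lactone. It makes the C2–C3 bond and a sacrificial bond from the aldehyde oxygen to the future hydroxymethyl carbon.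
3. The lactone comes from Evans alkylation of a succinate imide with the dihydrobenzofuran-6-ylmethyl bromide. The dihydrobenzofuran comes from dirhodium-catalysed C–H insertion of an aryl diazoacetate built from 3,5-dimethoxybenzyl alcohol (ortho-lithiation/oxalate, mono-demethylation) and silylated vanillyl alcohol.
4. Feature: on the tetrahydrofuran (O1, C2, C3, C4, C5) the C3 hydroxymethyl is cis to the C4 arylmethyl arm and trans to the C2 aryl. The cis C3/C4 relation is the same as the C2–C3 bond lying anti to the arm on the five-membered ring O1–C5–C4–C3–C(hydroxymethyl carbon), which is the butyrolactone and ketene-acetal ring.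
5. Ring order: dihydrobenzofuran (step 8), butyrolactone (step 16), temporary oxetane (step 19), tetrahydrofuran (step 22).

Key step: step 19

Assumption: the tert-leucinate dirhodium catalyst is taken to show its usual sense with 2-(benzyloxy)aryl diazoacetates (S ligand gives the 2R dihydrobenzofuran), so the R ligand is specified in step 8; if this doubly ortho-substituted carbenoid reverses the sense, the S catalyst is used and nothing else changes.

Abbreviations: TBS = tert-butyldimethylsilyl; TIPS = triisopropylsilyl; TBDPS = tert-butyldiphenylsilyl; DBF = the (2S,3R)-3-(TBDPSOCH2)-4-methoxy-2-[3-methoxy-4-(TIPSO)phenyl]-2,3-dihydro-1-benzofuran-6-yl group.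

**Route**

Step 1
Reactants: 1 (3,5-dimethoxyphenyl)methanol
Product: 2 tert-butyl[(3,5-dimethoxyphenyl)methoxy]dimethylsilane
Conditions: TBSCl, imidazole, DMF, rt
Reagents that add atoms: tert-butyldimethylsilyl chloride, CC(C)(C)[Si](C)(C)Cl
Why: Imidazole-promoted silylation of the primary benzylic alcohol masks the hydroxyl for the lithiation that follows.

Step 2
Reactants: 2 tert-butyl[(3,5-dimethoxyphenyl)methoxy]dimethylsilane
Product: 4 methyl 2-[4-(TBSOCH2)-2,6-dimethoxyphenyl]-2-oxoacetate, via aryllithium 3 (not isolated)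
Conditions: n-BuLi, THF, 0 °C; cannulated into (CO2Me)2 (3 equiv), THF, −78 °C; NH4Cl
Reagents that add atoms: dimethyl oxalate, COC(=O)C(=O)OC
Why: Directed ortho-metalation takes place at the one position flanked by both methoxy groups, and inverse addition of the aryllithium to excess oxalate (acylation of an organolithium by a diester) should stop at the hindered α-keto ester.

Step 3
Reactants: 4 methyl 2-[4-(TBSOCH2)-2,6-dimethoxyphenyl]-2-oxoacetate
Product: 5 methyl 2-[4-(TBSOCH2)-2-hydroxy-6-methoxyphenyl]-2-oxoacetate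
Conditions: BCl3 (1.1 equiv), CH2Cl2, −78 → −40 °C; aq NaHCO3
Reagents that add atoms: none
Why: Chelation-controlled Lewis-acid ether cleavage: BCl3 held between the ketone oxygen and one ortho methoxy group removes that methyl as chloromethane, the resulting aryloxyboron chelate shuts off the second methoxy group, and the silyl ether should survive at low temperature.

Step 4
Reactants: 6 vanillin
Product: 7 3-methoxy-4-(TIPSO)benzaldehyde
Conditions: TIPSCl, imidazole, DMF, rt
Reagents that add atoms: triisopropylsilyl chloride, CC(C)[Si](Cl)(C(C)C)C(C)C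
Why: Imidazole-promoted silylation of the phenol, with the bulky triisopropylsilyl ether chosen because it must later withstand methoxide, hydride and amide bases.

Step 5
Reactants: 7 3-methoxy-4-(TIPSO)benzaldehyde
Product: 8 [3-methoxy-4-(TIPSO)phenyl]methanol
Conditions: NaBH4, MeOH, 0 °C
Reagents that add atoms: none
Why: Borohydride reduction of an aromatic aldehyde to the benzylic alcohol, with no other reducible group present.

Step 6
Reactants: 5 methyl 2-[4-(TBSOCH2)-2-hydroxy-6-methoxyphenyl]-2-oxoacetate; 8 [3-methoxy-4-(TIPSO)phenyl]methanol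
Product: 9 methyl 2-[4-(TBSOCH2)-2-methoxy-6-{[3-methoxy-4-(TIPSO)phenyl]methoxy}phenyl]-2-oxoacetate
Conditions: PPh3, DIAD, THF, 0 °C → rt
Reagents that add atoms: none
Why: Mitsunobu etherification joins the phenol, acidified by its ortho keto ester, to the primary benzylic alcohol under neutral conditions that spare both silyl ethers and need no benzylic halide.

Step 7
Reactants: 9 keto ester benzyl ether
Product: 11 methyl 2-diazo-2-[4-(TBSOCH2)-2-methoxy-6-{[3-methoxy-4-(TIPSO)phenyl]methoxy}phenyl]acetate, via tosylhydrazone 10 (not isolated)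
Conditions: TsNHNH2, MeOH, 50 °C; evaporate; DBU, CH2Cl2, 0 °C → rt
Reagents that add atoms: 4-methylbenzenesulfonohydrazide, Cc1ccc(cc1)S(=O)(=O)NN
Why: The activated ketone of the α-keto ester condenses with tosylhydrazide and base then expels sulfinate (Bamford–Stevens diazo synthesis), the usual entry to aryl diazoacetates that are too hindered for diazo transfer.

Step 8
Reactants: 11 aryl diazoacetate
Product: 12 methyl (2S,3R)-6-(TBSOCH2)-4-methoxy-2-[3-methoxy-4-(TIPSO)phenyl]-2,3-dihydro-1-benzofuran-3-carboxylate (cis)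
Conditions: Rh2(R-PTTL)4 (dirhodium tetrakis[N-phthaloyl-(R)-tert-leucinate], 1 mol %), toluene, −60 °C, slow addition
Reagents that add atoms: none
Why: Intramolecular 1,5 carbenoid C–H insertion of the dirhodium carbenoid into the benzylic O–CH2 bond, which is far more reactive than the O–CH3 bond on the other side, closes the dihydrofuran ring; the chiral carboxylate ligands select one enantiotopic hydrogen and so set C2 (S), and the concerted insertion places aryl and ester cis, giving C3 (R).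

Step 9
Reactants: 12 cis ester
Product: 13 methyl (2S,3S)-6-(TBSOCH2)-4-methoxy-2-[3-methoxy-4-(TIPSO)phenyl]-2,3-dihydro-1-benzofuran-3-carboxylate (trans)
Conditions: NaOMe (0.3 equiv), MeOH–THF, 0 °C → rt
Reagents that add atoms: none
Why: Base-mediated epimerisation through the ester enolate inverts only C3 and should settle on the thermodynamically favoured trans isomer, while C2 is not acidic and keeps its configuration.

Step 10
Reactants: 13 trans ester
Product: 14 [(2S,3R)-6-(TBSOCH2)-4-methoxy-2-[3-methoxy-4-(TIPSO)phenyl]-2,3-dihydro-1-benzofuran-3-yl]methanol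
Conditions: LiBH4, THF–MeOH, 0 °C → rt
Reagents that add atoms: none
Why: LiBH4 reduction of the methyl ester to the primary alcohol leaves the silyl ethers and both stereocentres untouched.

Step 11
Reactants: 14 primary alcohol
Product: 15 TBDPS ether of 14 (DBF-CH2OTBS)
Conditions: TBDPSCl, imidazole, DMF, rt
Reagents that add atoms: tert-butyldiphenylsilyl chloride, CC(C)(C)[Si](Cl)(c1ccccc1)c1ccccc1
Why: Silylation of the primary alcohol as the acid-robust tert-butyldiphenylsilyl ether allows the benzylic TBS ether to be removed selectively in the next step.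

Step 12
Reactants: 15 DBF-CH2OTBS
Product: 16 DBF-methanol (DBF-CH2OH)
Conditions: CSA (0.1 equiv), MeOH–CH2Cl2, 0 °C
Reagents that add atoms: none
Why: Acid-catalysed methanolysis of silyl ethers is markedly faster for the primary alkyl TBS ether than for the TBDPS ether or the aryl TIPS ether, so only the benzylic hydroxyl should be released.

Step 13
Reactants: 16 DBF-methanol
Product: 17 DBF-methyl bromide (DBF-CH2Br)
Conditions: CBr4, PPh3, CH2Cl2, 0 °C
Reagents that add atoms: carbon tetrabromide, BrC(Br)(Br)Br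
Why: Appel bromination converts the primary benzylic alcohol into the bromide under neutral conditions compatible with the silyl ethers.

Step 14
Reactants: 18 4-methoxy-4-oxobutanoic acid (monomethyl succinate); 19 (4S)-4-benzyl-1,3-oxazolidin-2-one
Product: 21 methyl 4-[(4S)-4-benzyl-2-oxo-1,3-oxazolidin-3-yl]-4-oxobutanoate, via pivalic mixed anhydride 20 (not isolated)
Conditions: PivCl, Et3N, THF, −20 °C; then 19, LiCl, rt
Reagents that add atoms: none
Why: N-Acylation of the oxazolidinone by the mixed pivalic anhydride, promoted by LiCl, gives the succinate imide without touching the methyl ester.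

Step 15
Reactants: 21 succinate imide; 17 DBF-methyl bromide
Product: 23 methyl (3S)-4-[(4S)-4-benzyl-2-oxo-1,3-oxazolidin-3-yl]-3-(DBF-methyl)-4-oxobutanoate, via sodium enolate 22 (not isolated)
Conditions: NaN(SiMe3)2, THF, −78 °C; then 17, −78 → −30 °C
Reagents that add atoms: none
Why: Evans asymmetric alkylation: NaN(SiMe3)2 deprotonates the more acidic imide α-CH2 to the chelated Z-enolate, whose face opposite the auxiliary benzyl group is alkylated by the benzylic bromide, setting the new centre (S).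

Step 16
Reactants: 23 alkylated imide
Product: 25 (4S)-4-(DBF-methyl)oxolan-2-one, via hydroxy ester 24 (not isolated)
Conditions: NaBH4, THF–H2O, 0 °C → rt; then PPTS, CH2Cl2, rt
Reagents that add atoms: none
Why: NaBH4 in wet THF reduces the exocyclic imide carbonyl in preference to the methyl ester (reductive removal of the auxiliary), and the γ-hydroxy ester then lactonises without touching the stereocentre.

Step 17
Reactants: 25 lactone
Product: 27 (3S)-5-(TBSO)-3-(DBF-methyl)-2,3-dihydrofuran (ketene silyl acetal), via lithium enolate 26 (not isolated)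
Conditions: LiN(iPr)2, THF, −78 °C; TBSCl, DMPU, −78 °C → rt; pentane, filtration, used crude
Reagents that add atoms: tert-butyldimethylsilyl chloride, CC(C)(C)[Si](C)(C)Cl
Why: O-Silylation of the lactone lithium enolate (ketene silyl acetal formation) takes place at the only acidic C–H position and leaves the adjacent stereocentre unchanged.

Step 18
Reactants: 28 isovanillin
Product: 29 3-(TBSO)-4-methoxybenzaldehyde
Conditions: TBSCl, imidazole, CH2Cl2, rt
Reagents that add atoms: tert-butyldimethylsilyl chloride, CC(C)(C)[Si](C)(C)Cl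
Why: Imidazole-promoted silylation protects the phenol so that it can neither quench the excited state nor protonate the ketene acetal.

Step 19
Reactants: 27 ketene silyl acetal; 29 3-(TBSO)-4-methoxybenzaldehyde
Product: 30 (1R,4S,5R,6R)-1-(TBSO)-6-[3-(TBSO)-4-methoxyphenyl]-4-(DBF-methyl)-2,7-dioxabicyclo[3.2.0]heptane (6-aryl drawn endo)
Conditions: hν (350 nm, Pyrex), degassed MeCN, −10 °C, argon
Reagents that add atoms: none
Why: Light above 320 nm is absorbed only by 29, whose triplet state is intercepted by the electron-rich ketene acetal double bond of 27 through a charge-transfer exciplex; the carbonyl carbon bonds to C4 of 27 and the carbonyl oxygen closes onto the doubly oxygenated C5 of 27 after spin inversion, a stepwise Paternò–Büchi [2+2] that joins the two partners one to one with every atom of both kept in 30. The closest known reaction type is the photocycloaddition of aromatic aldehydes to 2-silyloxy-4,5-dihydrofurans (ketene silyl acetals of γ-butyrolactone), which gives 2-alkoxy-2-silyloxyoxetanes. The oxetane is closed by recombination of the 1,4-biradical or ion pair (oxygen to the acetal carbon, four-membered), and it is cis-fused because a trans fusion of a four- and a five-membered ring is too strained. Of the three new stereocentres of 30, C5 (the new C–C bond) should be set anti to the arylmethyl group on the neighbouring C4, which shields one face of the nearly planar ring; C1 follows from the cis fusion; C6 (endo or exo aryl) is left uncontrolled because that carbon is re-set in step 22. The step needs the oxygen-to-acetal-carbon orientation, which cyclic enol ethers of the 2,3-dihydrofuran type already show with aromatic aldehydes and which the silyloxy group reinforces: it makes the alkene a stronger donor whose β-carbon (C4 of 27) is the nucleophilic site and whose C5 takes the positive charge, a polarisation that acetonitrile supports. It also needs attack anti to the arm, which the single stereocentre next to the reacting carbon provides.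

Step 20
Reactants: 30 silyl ortho-ester oxetane (crude)
Product: 31 (3R,4S)-3-{(R)-hydroxy[3-(TBSO)-4-methoxyphenyl]methyl}-4-(DBF-methyl)oxolan-2-one
Conditions: AcOH–THF–H2O, 0 °C
Reagents that add atoms: none
Why: Mild acid hydrolysis of the strained silyl ortho ester opens the oxetane at the C1–O7 bond and expels the silyl group (ortho ester hydrolysis), unmasking the aldol-type hydroxy lactone with the trans C3/C4 relationship intact.

Step 21
Reactants: 31 hydroxy lactone
Product: 32 (2S,3S)-2-{(R)-hydroxy[3-(TBSO)-4-methoxyphenyl]methyl}-3-(DBF-methyl)butane-1,4-diol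
Conditions: LiBH4, THF, 0 °C → rt
Reagents that add atoms: none
Why: LiBH4 reduction of the γ-lactone gives the 1,4-diol without touching the stereocentres or the silyl ethers.

Step 22
Reactants: 32 triol
Product: 33 [(2R,3S,4S)-2-[3-(TBSO)-4-methoxyphenyl]-4-(DBF-methyl)oxolan-3-yl]methanol
Conditions: CSA (5 mol %), CH2Cl2 (dilute), 0 °C, short reaction time; Et3N quench
Reagents that add atoms: none
Why: Acid-catalysed SN1 cycloetherification: the 4-methoxybenzylic cation is captured 5-exo by the hydroxymethyl group on C4 (the other primary hydroxyl could only form an oxetane), and the aryl group settles trans to the C3 substituent, so both carbinol epimers should converge on the 2R configuration.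

Step 23
Reactants: 33 tris-silyl ether
Product: 34 [(2R,3S,4S)-2-(3-hydroxy-4-methoxyphenyl)-4-{[(2S,3R)-2-(4-hydroxy-3-methoxyphenyl)-3-(hydroxymethyl)-4-methoxy-2,3-dihydro-1-benzofuran-6-yl]methyl}oxolan-3-yl]methanol (CNP0242386.1)
Conditions: Bu4NF, AcOH, THF, 0 °C → rt
Reagents that add atoms: none
Why: Buffered fluoride desilylation removes the three silyl ethers in one operation without acid or strong base, which the benzylic ethers of the product would not tolerate.

**Compound list**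

1 | (3,5-dimethoxyphenyl)methanol | COc1cc(CO)cc(OC)c1 | starting material
2 | tert-butyl[(3,5-dimethoxyphenyl)methoxy]dimethylsilane | COc1cc(CO[Si](C)(C)C(C)(C)C)cc(OC)c1 | intermediate
3 | [4-(TBSOCH2)-2,6-dimethoxyphenyl]lithium | [Li]c1c(OC)cc(CO[Si](C)(C)C(C)(C)C)cc1OC | intermediate
4 | methyl 2-[4-(TBSOCH2)-2,6-dimethoxyphenyl]-2-oxoacetate | COC(=O)C(=O)c1c(OC)cc(CO[Si](C)(C)C(C)(C)C)cc1OC | intermediate
5 | methyl 2-[4-(TBSOCH2)-2-hydroxy-6-methoxyphenyl]-2-oxoacetate | COC(=O)C(=O)c1c(O)cc(CO[Si](C)(C)C(C)(C)C)cc1OC | intermediate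
6 | vanillin | COc1cc(C=O)ccc1O | starting material
7 | 3-methoxy-4-[(triisopropylsilyl)oxy]benzaldehyde | COc1cc(C=O)ccc1O[Si](C(C)C)(C(C)C)C(C)C | intermediate
8 | {3-methoxy-4-[(triisopropylsilyl)oxy]phenyl}methanol | COc1cc(CO)ccc1O[Si](C(C)C)(C(C)C)C(C)C | intermediate
9 | methyl 2-[4-(TBSOCH2)-2-methoxy-6-({3-methoxy-4-[(triisopropylsilyl)oxy]phenyl}methoxy)phenyl]-2-oxoacetate | COC(=O)C(=O)c1c(OC)cc(CO[Si](C)(C)C(C)(C)C)cc1OCc1ccc(O[Si](C(C)C)(C(C)C)C(C)C)c(OC)c1 | intermediate
10 | N-tosylhydrazone of 9 | COC(=O)C(=NNS(=O)(=O)c1ccc(C)cc1)c1c(OC)cc(CO[Si](C)(C)C(C)(C)C)cc1OCc1ccc(O[Si](C(C)C)(C(C)C)C(C)C)c(OC)c1 | intermediate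
11 | methyl 2-diazo-2-[4-(TBSOCH2)-2-methoxy-6-({3-methoxy-4-[(triisopropylsilyl)oxy]phenyl}methoxy)phenyl]acetate | COC(=O)C(=[N+]=[N-])c1c(OC)cc(CO[Si](C)(C)C(C)(C)C)cc1OCc1ccc(O[Si](C(C)C)(C(C)C)C(C)C)c(OC)c1 | intermediate
12 | methyl (2S,3R)-6-(TBSOCH2)-4-methoxy-2-[3-methoxy-4-(TIPSO)phenyl]-2,3-dihydro-1-benzofuran-3-carboxylate (cis) | CC(C)(C)[Si](C)(C)OCc1cc(OC)c2c(c1)O[C@H](c1ccc(O[Si](C(C)C)(C(C)C)C(C)C)c(OC)c1)[C@@H]2C(=O)OC | intermediate
13 | methyl (2S,3S)-6-(TBSOCH2)-4-methoxy-2-[3-methoxy-4-(TIPSO)phenyl]-2,3-dihydro-1-benzofuran-3-carboxylate (trans) | CC(C)(C)[Si](C)(C)OCc1cc(OC)c2c(c1)O[C@H](c1ccc(O[Si](C(C)C)(C(C)C)C(C)C)c(OC)c1)[C@H]2C(=O)OC | intermediate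
14 | [(2S,3R)-6-(TBSOCH2)-4-methoxy-2-[3-methoxy-4-(TIPSO)phenyl]-2,3-dihydro-1-benzofuran-3-yl]methanol | CC(C)(C)[Si](C)(C)OCc1cc(OC)c2c(c1)O[C@H](c1ccc(O[Si](C(C)C)(C(C)C)C(C)C)c(OC)c1)[C@H]2CO | intermediate
15 | (2S,3R)-6-(TBSOCH2)-3-(TBDPSOCH2)-4-methoxy-2-[3-methoxy-4-(TIPSO)phenyl]-2,3-dihydro-1-benzofuran | CC(C)(C)[Si](C)(C)OCc1cc(OC)c2c(c1)O[C@H](c1ccc(O[Si](C(C)C)(C(C)C)C(C)C)c(OC)c1)[C@H]2CO[Si](c1ccccc1)(c1ccccc1)C(C)(C)C | intermediate
16 | [(2S,3R)-3-(TBDPSOCH2)-4-methoxy-2-[3-methoxy-4-(TIPSO)phenyl]-2,3-dihydro-1-benzofuran-6-yl]methanol | OCc1cc(OC)c2c(c1)O[C@H](c1ccc(O[Si](C(C)C)(C(C)C)C(C)C)c(OC)c1)[C@H]2CO[Si](c1ccccc1)(c1ccccc1)C(C)(C)C | intermediate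
17 | (2S,3R)-6-(bromomethyl)-3-(TBDPSOCH2)-4-methoxy-2-[3-methoxy-4-(TIPSO)phenyl]-2,3-dihydro-1-benzofuran | BrCc1cc(OC)c2c(c1)O[C@H](c1ccc(O[Si](C(C)C)(C(C)C)C(C)C)c(OC)c1)[C@H]2CO[Si](c1ccccc1)(c1ccccc1)C(C)(C)C | intermediate
18 | 4-methoxy-4-oxobutanoic acid | COC(=O)CCC(=O)O | starting material
19 | (4S)-4-benzyl-1,3-oxazolidin-2-one | O=C1OC[C@H](Cc2ccccc2)N1 | starting material
20 | 4-methoxy-4-oxobutanoic pivalic anhydride | COC(=O)CCC(=O)OC(=O)C(C)(C)C | intermediate
21 | methyl 4-[(4S)-4-benzyl-2-oxo-1,3-oxazolidin-3-yl]-4-oxobutanoate | COC(=O)CCC(=O)N1[C@@H](Cc2ccccc2)COC1=O | intermediate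
22 | sodium (Z)-enolate of 21 | [Na+].COC(=O)C/C=C(\[O-])N1[C@@H](Cc2ccccc2)COC1=O | intermediate
23 | methyl (3S)-4-[(4S)-4-benzyl-2-oxo-1,3-oxazolidin-3-yl]-3-(DBF-methyl)-4-oxobutanoate | O=C1OC[C@H](Cc2ccccc2)N1C(=O)[C@@H](Cc1cc(OC)c2c(c1)O[C@H](c1ccc(O[Si](C(C)C)(C(C)C)C(C)C)c(OC)c1)[C@H]2CO[Si](c1ccccc1)(c1ccccc1)C(C)(C)C)CC(=O)OC | intermediate
24 | methyl (3S)-3-(DBF-methyl)-4-hydroxybutanoate | OC[C@@H](Cc1cc(OC)c2c(c1)O[C@H](c1ccc(O[Si](C(C)C)(C(C)C)C(C)C)c(OC)c1)[C@H]2CO[Si](c1ccccc1)(c1ccccc1)C(C)(C)C)CC(=O)OC | intermediate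
25 | (4S)-4-(DBF-methyl)oxolan-2-one | O=C5OC[C@@H](Cc1cc(OC)c2c(c1)O[C@H](c1ccc(O[Si](C(C)C)(C(C)C)C(C)C)c(OC)c1)[C@H]2CO[Si](c1ccccc1)(c1ccccc1)C(C)(C)C)C5 | intermediate
26 | lithium enolate of 25 | [Li+].[O-]C5=C[C@H](Cc1cc(OC)c2c(c1)O[C@H](c1ccc(O[Si](C(C)C)(C(C)C)C(C)C)c(OC)c1)[C@H]2CO[Si](c1ccccc1)(c1ccccc1)C(C)(C)C)CO5 | intermediate
27 | tert-butyl{[(3S)-3-(DBF-methyl)-2,3-dihydrofuran-5-yl]oxy}dimethylsilane | CC(C)(C)[Si](C)(C)OC5=C[C@H](Cc1cc(OC)c2c(c1)O[C@H](c1ccc(O[Si](C(C)C)(C(C)C)C(C)C)c(OC)c1)[C@H]2CO[Si](c1ccccc1)(c1ccccc1)C(C)(C)C)CO5 | intermediate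
28 | isovanillin | COc1ccc(C=O)cc1O | starting material
29 | 3-[(tert-butyldimethylsilyl)oxy]-4-methoxybenzaldehyde | COc1ccc(C=O)cc1O[Si](C)(C)C(C)(C)C | intermediate
30 | (1R,4S,5R,6R)-1-(TBSO)-6-[3-(TBSO)-4-methoxyphenyl]-4-(DBF-methyl)-2,7-dioxabicyclo[3.2.0]heptane | COc1ccc([C@@H]2O[C@]3(O[Si](C)(C)C(C)(C)C)OC[C@@H](Cc4cc(OC)c5c(c4)O[C@H](c4ccc(O[Si](C(C)C)(C(C)C)C(C)C)c(OC)c4)[C@H]5CO[Si](c4ccccc4)(c4ccccc4)C(C)(C)C)[C@H]23)cc1O[Si](C)(C)C(C)(C)C | intermediate
31 | (3R,4S)-3-{(R)-hydroxy[3-(TBSO)-4-methoxyphenyl]methyl}-4-(DBF-methyl)oxolan-2-one | COc1ccc([C@H](O)[C@@H]5C(=O)OC[C@H]5Cc4cc(OC)c6c(c4)O[C@H](c4ccc(O[Si](C(C)C)(C(C)C)C(C)C)c(OC)c4)[C@H]6CO[Si](c4ccccc4)(c4ccccc4)C(C)(C)C)cc1O[Si](C)(C)C(C)(C)C | intermediate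
32 | (2S,3S)-2-{(R)-hydroxy[3-(TBSO)-4-methoxyphenyl]methyl}-3-(DBF-methyl)butane-1,4-diol | COc1ccc([C@H](O)[C@H](CO)[C@@H](CO)Cc4cc(OC)c6c(c4)O[C@H](c4ccc(O[Si](C(C)C)(C(C)C)C(C)C)c(OC)c4)[C@H]6CO[Si](c4ccccc4)(c4ccccc4)C(C)(C)C)cc1O[Si](C)(C)C(C)(C)C | intermediate
33 | [(2R,3S,4S)-2-[3-(TBSO)-4-methoxyphenyl]-4-(DBF-methyl)oxolan-3-yl]methanol | COc1ccc([C@@H]2OC[C@@H](Cc3cc(OC)c4c(c3)O[C@H](c3ccc(O[Si](C(C)C)(C(C)C)C(C)C)c(OC)c3)[C@H]4CO[Si](c3ccccc3)(c3ccccc3)C(C)(C)C)[C@H]2CO)cc1O[Si](C)(C)C(C)(C)C | intermediate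
34 | [(2R,3S,4S)-2-(3-hydroxy-4-methoxyphenyl)-4-{[(2S,3R)-2-(4-hydroxy-3-methoxyphenyl)-3-(hydroxymethyl)-4-methoxy-2,3-dihydro-1-benzofuran-6-yl]methyl}oxolan-3-yl]methanol | COc1ccc([C@@H]2OC[C@@H](Cc3cc(OC)c4c(c3)O[C@H](c3ccc(O)c(OC)c3)[C@H]4CO)[C@H]2CO)cc1O | target

**Totals**

Total step count: 23. Longest linear sequence: 19 steps (steps 1–3, 6–13, 15–17, 19–23, from compound 1).

**Steps most likely to fail**

Step 19 (Paternò–Büchi). What may go wrong: the excited aldehyde, whose alkoxy groups lower its reactivity, may add in the reverse orientation or abstract hydrogen instead of cycloadding, and the silyl ortho ester may hydrolyse or revert during irradiation, so that little oxetane survives. Fallback (thermal in place of photochemical C–C bond formation): setting out from lactone 25, the lithium enolate 26 (LiN(iPr)2, THF, −78 °C) is added to aldehyde 29 in an aldol reaction (aq NH4Cl quench), which again should take place anti to the arylmethyl group. This should give hydroxy lactone 31 together with its carbinol epimer, (3R,4S)-3-{(S)-hydroxy[3-(TBSO)-4-methoxyphenyl]methyl}-4-(DBF-methyl)oxolan-2-one F1. The route is rejoined at 31 (step 21), and F1 is carried along because step 22 erases the carbinol centre.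

Step 8 (C–H insertion). What may go wrong: poor enantiofacial discrimination at a carbenoid flanked by two ortho oxygen substituents, so that the ester is formed in low enantiomeric purity. Fallback (resolution in place of asymmetric catalysis): setting out from diazo ester 11, achiral Rh2(OAc)4 in CH2Cl2 should give cis ester 12 together with its enantiomer, the (2R,3S) cis ester F2. Epimerisation as in step 9 gives 13 and its enantiomer, the (2R,3R) trans ester F3, and reduction as in step 10 gives 14 and its enantiomer, the (2R,3S) alcohol F4. Esterification with (S)-2-methoxy-2-phenylacetic acid (DCC, DMAP, CH2Cl2) gives the diastereomeric esters, the (S)-O-methylmandelate of 14 F5 and the (S)-O-methylmandelate of the enantiomer F6, which are separated by chromatography or crystallisation. LiBH4 cleavage of F5 returns enantiopure 14, where the route is rejoined (step 11).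

Step 22 (cycloetherification). What may go wrong: the benzylic cation, or the product ether once re-ionised by the acid, may alkylate the electron-rich benzene ring of the arm ortho to its CH2 group and close a six-membered carbocycle in place of the tetrahydrofuran, or the 2,3-cis ether may persist. Fallback (closure without a cation): it sets out from triol 32 as the carbinol epimer drawn, which the endo photoadduct supplies; the other epimer is set aside at 31 because this closure retains the C2 configuration. Both primary hydroxyls are tosylated (TsCl, pyridine, 0 °C) to the bis-tosylate F7. NaH in THF turns the benzylic hydroxyl into an alkoxide that displaces the tosylate on the C4 side in a 5-exo-tet Williamson closure (the other tosylate could only give an oxetane), giving the tetrahydrofuran tosylate F8. CsOAc with 18-crown-6 in DMF at 60 °C exchanges the remaining tosylate for acetate, giving the tetrahydrofuran acetate F9, and LiBH4 removes the acetyl group to return to 33 (step 23).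

**Further compounds**

F1 | step 19 | (3R,4S)-3-{(S)-hydroxy[3-(TBSO)-4-methoxyphenyl]methyl}-4-(DBF-methyl)oxolan-2-one | COc1ccc([C@@H](O)[C@@H]5C(=O)OC[C@H]5Cc4cc(OC)c6c(c4)O[C@H](c4ccc(O[Si](C(C)C)(C(C)C)C(C)C)c(OC)c4)[C@H]6CO[Si](c4ccccc4)(c4ccccc4)C(C)(C)C)cc1O[Si](C)(C)C(C)(C)C
F2 | step 8 | methyl (2R,3S)-6-(TBSOCH2)-4-methoxy-2-[3-methoxy-4-(TIPSO)phenyl]-2,3-dihydro-1-benzofuran-3-carboxylate (cis, enantiomer of 12) | CC(C)(C)[Si](C)(C)OCc1cc(OC)c2c(c1)O[C@@H](c1ccc(O[Si](C(C)C)(C(C)C)C(C)C)c(OC)c1)[C@H]2C(=O)OC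
F3 | step 8 | methyl (2R,3R)-6-(TBSOCH2)-4-methoxy-2-[3-methoxy-4-(TIPSO)phenyl]-2,3-dihydro-1-benzofuran-3-carboxylate (trans, enantiomer of 13) | CC(C)(C)[Si](C)(C)OCc1cc(OC)c2c(c1)O[C@@H](c1ccc(O[Si](C(C)C)(C(C)C)C(C)C)c(OC)c1)[C@@H]2C(=O)OC
F4 | step 8 | [(2R,3S)-6-(TBSOCH2)-4-methoxy-2-[3-methoxy-4-(TIPSO)phenyl]-2,3-dihydro-1-benzofuran-3-yl]methanol (enantiomer of 14) | CC(C)(C)[Si](C)(C)OCc1cc(OC)c2c(c1)O[C@@H](c1ccc(O[Si](C(C)C)(C(C)C)C(C)C)c(OC)c1)[C@@H]2CO
F5 | step 8 | [(2S,3R)-6-(TBSOCH2)-4-methoxy-2-[3-methoxy-4-(TIPSO)phenyl]-2,3-dihydro-1-benzofuran-3-yl]methyl (2S)-2-methoxy-2-phenylacetate | CC(C)(C)[Si](C)(C)OCc1cc(OC)c2c(c1)O[C@H](c1ccc(O[Si](C(C)C)(C(C)C)C(C)C)c(OC)c1)[C@H]2COC(=O)[C@@H](OC)c1ccccc1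
F6 | step 8 | [(2R,3S)-6-(TBSOCH2)-4-methoxy-2-[3-methoxy-4-(TIPSO)phenyl]-2,3-dihydro-1-benzofuran-3-yl]methyl (2S)-2-methoxy-2-phenylacetate | CC(C)(C)[Si](C)(C)OCc1cc(OC)c2c(c1)O[C@@H](c1ccc(O[Si](C(C)C)(C(C)C)C(C)C)c(OC)c1)[C@@H]2COC(=O)[C@@H](OC)c1ccccc1
F7 | step 22 | (2S,3S)-2-{(R)-hydroxy[3-(TBSO)-4-methoxyphenyl]methyl}-3-(DBF-methyl)butane-1,4-diyl bis(4-methylbenzenesulfonate) | COc1ccc([C@H](O)[C@H](COS(=O)(=O)c2ccc(C)cc2)[C@@H](COS(=O)(=O)c2ccc(C)cc2)Cc4cc(OC)c6c(c4)O[C@H](c4ccc(O[Si](C(C)C)(C(C)C)C(C)C)c(OC)c4)[C@H]6CO[Si](c4ccccc4)(c4ccccc4)C(C)(C)C)cc1O[Si](C)(C)C(C)(C)C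
F8 | step 22 | [(2R,3S,4S)-2-[3-(TBSO)-4-methoxyphenyl]-4-(DBF-methyl)oxolan-3-yl]methyl 4-methylbenzenesulfonate | COc1ccc([C@@H]2OC[C@@H](Cc3cc(OC)c4c(c3)O[C@H](c3ccc(O[Si](C(C)C)(C(C)C)C(C)C)c(OC)c3)[C@H]4CO[Si](c3ccccc3)(c3ccccc3)C(C)(C)C)[C@H]2COS(=O)(=O)c2ccc(C)cc2)cc1O[Si](C)(C)C(C)(C)C
F9 | step 22 | [(2R,3S,4S)-2-[3-(TBSO)-4-methoxyphenyl]-4-(DBF-methyl)oxolan-3-yl]methyl acetate | COc1ccc([C@@H]2OC[C@@H](Cc3cc(OC)c4c(c3)O[C@H](c3ccc(O[Si](C(C)C)(C(C)C)C(C)C)c(OC)c3)[C@H]4CO[Si](c3ccccc3)(c3ccccc3)C(C)(C)C)[C@H]2COC(C)=O)cc1O[Si](C)(C)C(C)(C)C
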